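The synthesis rests on disconnecting the bond between C8 of ring A and the lavandulyl CH2 (C1''). C8 lies between the pyranone oxygen O1 and the C7 hydroxyl; it is therefore the position at which 7-hydroxychromone takes up iodine, and the lavandulyl stereocentre sits one carbon away from C1'', so a primary organozinc at C1'' carries it unchanged. In the key step a base-free Negishi sp2–sp3 coupling joins the complete, bis-silylated (2S)-8-iodoflavanone (C2 set beforehand by asymmetric aryl conjugate addition to the iodochromone) with (S)-lavandulylzinc iodide (stereocentre from an Evans deconjugative prenylation), leaving only desilylation.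

Key step: step 10

Remark on numbering: flavanone numbering is used (O1, C2–C8a; B-ring atoms primed); C1'' is the lavandulyl CH2 and C2'' its stereocentre; TBS = tert-butyldimethylsilyl.

Remark on the chemistry: t-BuPyOx is assumed to show the same facial sense with chromones as with 3-substituted cyclic enones, so the (R)-ligand is specified for the (2S)-flavanone; were the sense opposite, the (S)-ligand would be used with no other change.

Step 1
Reactants: 1 (S)-4-benzyl-2-oxazolidinone; 2 3-methylbut-2-enoyl chloride
Product: 3 (S)-4-benzyl-3-(3-methylbut-2-enoyl)oxazolidin-2-one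
Conditions: n-BuLi, THF, −78 °C; then 2, −78 → 0 °C
Reagents that add atoms: none
Why: N-acylation of the lithiated oxazolidinone by the acid chloride (formation of an Evans imide), which does not touch the auxiliary stereocentre.

Step 2
Reactants: 3 (S)-4-benzyl-3-(3-methylbut-2-enoyl)oxazolidin-2-one; 4 prenyl bromide (1-bromo-3-methylbut-2-ene)
Product: 6 (4S)-4-benzyl-3-[(2S)-5-methyl-2-(prop-1-en-2-yl)hex-4-enoyl]oxazolidin-2-one, via sodium Z-dienolate 5 (not isolated)
Conditions: NaHMDS (1.05 equiv), THF, −78 °C; then 4, −78 → −40 °C; cold NH4Cl quench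
Reagents that add atoms: none
Why: Evans asymmetric alkylation in its deconjugative form: γ-deprotonation gives the chelated Z-dienolate, which is alkylated at the α-carbon by SN2 attack on the primary allylic bromide from the face opposite the C4 benzyl group, so that the lavandulyl stereocentre is set (2S) and the alkene moves out of conjugation to become the isopropenyl group.

Step 3
Reactants: 6 (4S)-4-benzyl-3-[(2S)-5-methyl-2-(prop-1-en-2-yl)hex-4-enoyl]oxazolidin-2-one
Product: 7 (S)-lavandulol [(2S)-5-methyl-2-(prop-1-en-2-yl)hex-4-en-1-ol]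
Conditions: LiBH4, MeOH (1 equiv), Et2O, 0 °C; aq. NaOH work-up
Reagents that add atoms: none
Why: Reductive cleavage of the Evans imide by hydride attack at the exocyclic carbonyl, which involves no enolisation and should therefore keep the α-stereocentre and the position of the β,γ-alkene.

Step 4
Reactants: 7 (S)-lavandulol
Product: 8 (S)-lavandulyl iodide [(3S)-3-(iodomethyl)-2,6-dimethylhepta-1,5-diene]
Conditions: PPh3, I2, imidazole, CH2Cl2, 0 °C → rt
Reagents that add atoms: iodine, II
Why: Appel-type iodination of a primary alcohol by SN2 displacement at the CH2 carbon, which leaves the neighbouring stereocentre and both alkenes untouched.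

Step 5
Reactants: 9 7-hydroxychromone (7-hydroxy-4H-chromen-4-one)
Product: 10 7-hydroxy-8-iodo-4H-chromen-4-one
Conditions: N-iodosuccinimide (1.05 equiv), DMF, 0 °C → rt
Reagents that add atoms: N-iodosuccinimide, O=C1CCC(=O)N1I
Why: Electrophilic aromatic iodination of a phenol, expected at C8 because this carbon is ortho to the 7-OH, flanked by O1 and next to the ring fusion (the position that reacts in 2-naphthol-like 7-hydroxybenzopyranones), while C6 and the pyranone C3 are less nucleophilic.

Step 6
Reactants: 10 7-hydroxy-8-iodo-4H-chromen-4-one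
Product: 11 7-[(tert-butyldimethylsilyl)oxy]-8-iodo-4H-chromen-4-one
Conditions: TBSCl, imidazole, DMF, rt
Reagents that add atoms: tert-butyldimethylsilyl chloride, CC(C)(C)[Si](C)(C)Cl
Why: Standard O-silylation of a phenol with a silyl chloride and imidazole, giving an ether that is stable to the neutral palladium and zinc chemistry ahead and removable without acid.

Step 7
Reactants: 12 4-bromo-3-methoxyphenol
Product: 13 (4-bromo-3-methoxyphenoxy)(tert-butyl)dimethylsilane
Conditions: TBSCl, imidazole, DMF, rt
Reagents that add atoms: tert-butyldimethylsilyl chloride, CC(C)(C)[Si](C)(C)Cl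
Why: Standard O-silylation of a phenol, which masks the acidic OH before the halogen–lithium exchange.

Step 8
Reactants: 13 (4-bromo-3-methoxyphenoxy)(tert-butyl)dimethylsilane
Product: 15 {4-[(tert-butyldimethylsilyl)oxy]-2-methoxyphenyl}boronic acid, via aryllithium 14 (not isolated)
Conditions: n-BuLi, THF, −78 °C; B(OiPr)3, −78 °C → rt; 1 M HCl to pH 6, 0 °C
Reagents that add atoms: triisopropyl borate, CC(C)OB(OC(C)C)OC(C)C; water, O
Why: Bromine–lithium exchange followed by borylation with a trialkyl borate and hydrolysis, in which the silyl ether sits para to lithium so that no silyl migration to carbon can occur.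

Step 9
Reactants: 11 7-[(tert-butyldimethylsilyl)oxy]-8-iodo-4H-chromen-4-one; 15 {4-[(tert-butyldimethylsilyl)oxy]-2-methoxyphenyl}boronic acid
Product: 16 (2S)-7-[(tert-butyldimethylsilyl)oxy]-2-{4-[(tert-butyldimethylsilyl)oxy]-2-methoxyphenyl}-8-iodochroman-4-one
Conditions: Pd(OCOCF3)2 (5–10 mol %), (R)-t-BuPyOx (6–12 mol %), NH4PF6 (30 mol %), H2O (5 equiv), 15 (2–3 equiv), ClCH2CH2Cl, 60 °C
Reagents that add atoms: none
Why: Pd(II)-catalysed asymmetric conjugate addition of an arylboronic acid to a chromone, in which the cationic aryl–Pd(II)–PyOx species inserts the C2=C3 bond on the enone face left open by the ligand tert-butyl group to set C2 as (S), and protonolysis of the palladium enolate releases the flavanone in a redox-neutral, base-free cycle that should leave the C8–I bond and the silyl ethers alone.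

Step 10
Reactants: 16 (2S)-7-[(tert-butyldimethylsilyl)oxy]-2-{4-[(tert-butyldimethylsilyl)oxy]-2-methoxyphenyl}-8-iodochroman-4-one; 8 (S)-lavandulyl iodide
Product: 18 (2S)-7-[(tert-butyldimethylsilyl)oxy]-2-{4-[(tert-butyldimethylsilyl)oxy]-2-methoxyphenyl}-8-[(2R)-5-methyl-2-(prop-1-en-2-yl)hex-4-en-1-yl]chroman-4-one, via (S)-lavandulylzinc iodide 17 (not isolated)
Conditions: 8 (1.5 equiv), Zn dust (activated), LiCl, THF, 40 °C; then 16, Pd(OAc)2 (4 mol %), SPhos (8 mol %), THF, 25 → 45 °C
Reagents that add atoms: none
Why: Zinc inserts into the C–I bond of 8 (LiCl-assisted) to give the primary alkylzinc 17; Pd(0)/SPhos adds oxidatively to the C8–I bond of 16, the lavandulyl group passes from zinc to palladium and reductive elimination forms the C8–C1'' bond. The closest known reaction type is the Negishi coupling of primary alkylzinc halides with ortho,ortho-disubstituted aryl halides under bulky dialkylbiarylphosphine ligands. No ring is closed and no stereocentre is formed. The lavandulyl stereocentre (C2'') is β to the metal and could only be lost by β-hydride elimination and reinsertion, which the ligand disfavours by making reductive elimination fast, while C2 of ring C, which epimerises under base by retro-oxa-Michael opening, is spared because an organozinc needs no base. The step needs chemoselectivity for C8–I over the C4 ketone and the aryl silyl ethers, which the low nucleophilicity and basicity of RZnI secure, and site fidelity, which follows from the single iodine placed at C8.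

Step 11
Reactants: 18 (2S)-7-[(tert-butyldimethylsilyl)oxy]-2-{4-[(tert-butyldimethylsilyl)oxy]-2-methoxyphenyl}-8-[(2R)-5-methyl-2-(prop-1-en-2-yl)hex-4-en-1-yl]chroman-4-one
Product: 19 Alopecurone G [(2S)-7-hydroxy-2-(4-hydroxy-2-methoxyphenyl)-8-[(2R)-5-methyl-2-(prop-1-en-2-yl)hex-4-en-1-yl]chroman-4-one]
Conditions: TBAF (2.2 equiv), AcOH (2.4 equiv), THF, 0 °C
Reagents that add atoms: none
Why: Fluoride cleavage of both aryl silyl ethers, buffered with acetic acid so that no free phenoxide persists, which should keep ring C closed (no retro-oxa-Michael epimerisation at C2) and, being non-acidic, should not add the 7-OH to the isopropenyl group.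

Compound list
1 | (S)-4-benzyl-2-oxazolidinone | O=C1N[C@@H](Cc2ccccc2)CO1 | starting material
2 | 3-methylbut-2-enoyl chloride | CC(C)=CC(=O)Cl | starting material
3 | (S)-4-benzyl-3-(3-methylbut-2-enoyl)oxazolidin-2-one | CC(C)=CC(=O)N1C(=O)OC[C@@H]1Cc1ccccc1 | intermediate
4 | prenyl bromide (1-bromo-3-methylbut-2-ene) | CC(C)=CCBr | starting material
5 | sodium Z-dienolate of 3 (O and isopropenyl cis) | C=C(C)/C=C(\[O-])N1C(=O)OC[C@@H]1Cc1ccccc1.[Na+] | intermediate
6 | (4S)-4-benzyl-3-[(2S)-5-methyl-2-(prop-1-en-2-yl)hex-4-enoyl]oxazolidin-2-one | C=C(C)[C@H](CC=C(C)C)C(=O)N1C(=O)OC[C@@H]1Cc1ccccc1 | intermediate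
7 | (S)-lavandulol, (2S)-5-methyl-2-(prop-1-en-2-yl)hex-4-en-1-ol | C=C(C)[C@H](CC=C(C)C)CO | intermediate
8 | (S)-lavandulyl iodide, (3S)-3-(iodomethyl)-2,6-dimethylhepta-1,5-diene | C=C(C)[C@H](CC=C(C)C)CI | intermediate
9 | 7-hydroxychromone (7-hydroxy-4H-chromen-4-one) | O=c1ccoc2cc(O)ccc12 | starting material
10 | 7-hydroxy-8-iodo-4H-chromen-4-one | O=c1ccoc2c(I)c(O)ccc12 | intermediate
11 | 7-[(tert-butyldimethylsilyl)oxy]-8-iodo-4H-chromen-4-one | CC(C)(C)[Si](C)(C)Oc1ccc2c(=O)ccoc2c1I | intermediate
12 | 4-bromo-3-methoxyphenol | COc1cc(O)ccc1Br | starting material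
13 | (4-bromo-3-methoxyphenoxy)(tert-butyl)dimethylsilane | COc1cc(O[Si](C)(C)C(C)(C)C)ccc1Br | intermediate
14 | {4-[(tert-butyldimethylsilyl)oxy]-2-methoxyphenyl}lithium | COc1cc(O[Si](C)(C)C(C)(C)C)ccc1[Li] | intermediate
15 | {4-[(tert-butyldimethylsilyl)oxy]-2-methoxyphenyl}boronic acid | COc1cc(O[Si](C)(C)C(C)(C)C)ccc1B(O)O | intermediate
16 | (2S)-7-[(tert-butyldimethylsilyl)oxy]-2-{4-[(tert-butyldimethylsilyl)oxy]-2-methoxyphenyl}-8-iodochroman-4-one | CC(C)(C)[Si](C)(C)Oc1ccc2c(c1I)O[C@H](c1ccc(O[Si](C)(C)C(C)(C)C)cc1OC)CC2=O | intermediate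
17 | (S)-lavandulylzinc iodide, [(2S)-5-methyl-2-(prop-1-en-2-yl)hex-4-en-1-yl]zinc iodide | C=C(C)[C@H](CC=C(C)C)C[Zn]I | intermediate
18 | (2S)-7-[(tert-butyldimethylsilyl)oxy]-2-{4-[(tert-butyldimethylsilyl)oxy]-2-methoxyphenyl}-8-[(2R)-5-methyl-2-(prop-1-en-2-yl)hex-4-en-1-yl]chroman-4-one | C=C(C)[C@H](CC=C(C)C)Cc1c(O[Si](C)(C)C(C)(C)C)ccc2c1O[C@H](c1ccc(O[Si](C)(C)C(C)(C)C)cc1OC)CC2=O | intermediate
19 | Alopecurone G, (2S)-7-hydroxy-2-(4-hydroxy-2-methoxyphenyl)-8-[(2R)-5-methyl-2-(prop-1-en-2-yl)hex-4-en-1-yl]chroman-4-one | C=C(C)[C@H](CC=C(C)C)Cc1c(O)ccc2c1O[C@H](c1ccc(O)cc1OC)CC2=O | target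

Total step count: 11. Longest linear sequence: 6 steps (steps 1, 2, 3, 4, 10, 11); the chromone branch (steps 5, 6, 9) and the boronic acid branch (steps 7, 8, 9) are shorter.

Steps most likely to fail

Step 9. Facial discrimination may be poor and aryl transfer slow for the ortho-methoxy, electron-rich boronic acid. Protodeboronation and consumption of the C8–I bond by adventitious Pd(0) may compete. The fallback sets out from 11 and 15 and comes back at 16. Catalyst control at C2 is given up. The same C2–aryl bond is made with an achiral, more active Pd(II)/2,2'-bipyridine catalyst (Pd(OCOCF3)2, bipy, aqueous ClCH2CH2Cl, 60 °C), which should give the racemic iodoflavanone F1. F1 is resolved by preparative SFC on a polysaccharide chiral stationary phase, the (2S)-enantiomer being 16. The (2R)-iodoflavanone F2 is returned to F1 by catalytic DBU in toluene, which racemises C2 through reversible retro-oxa-Michael ring-opening, and is resolved again.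

Step 10. β-Hydride elimination from the hindered lavandulyl–palladium intermediate at the doubly ortho-oxygenated C8 may outrun reductive elimination, leading to loss of iodine and of the chain as a diene. Prolonged heating with zinc salts may also open ring C reversibly. The fallback sets out from 11 and 17 (made from 8 as in step 10) and comes back at 18. The order of the two fragment unions is inverted. The Negishi coupling is run on the achiral iodochromone 11, which has no C2 stereocentre and no enolisable position and so allows a more forcing catalyst (Pd-PEPPSI-IPent, THF/NMP, 60 °C) and a larger excess of 17, to give the lavandulylchromone F3. The aryl conjugate addition of 15 under the conditions of step 9 then sets C2 and should give 18 directly.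

Step 11. Phenoxide formation at O7 or O4' during desilylation may open ring C by retro-oxa-Michael reaction and erode the configuration at C2. The fallback sets out from 16 and comes back at 19. The silyl groups are removed before the lavandulyl chain is present, when acid can be used without danger to the alkenes and no phenoxide is formed (HCl, MeOH, 0 °C → rt), which should give the bis-phenol iodoflavanone F4. The Negishi coupling of F4 with 17 (added slowly and in excess; Pd(OAc)2/SPhos, THF, 25 °C) is of a type known to tolerate free phenols, because C–C bond formation outruns protonation of the alkylzinc. It then delivers 19 as the last step.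

Further compounds
F1 | step 9 | racemic 7-[(tert-butyldimethylsilyl)oxy]-2-{4-[(tert-butyldimethylsilyl)oxy]-2-methoxyphenyl}-8-iodochroman-4-one | CC(C)(C)[Si](C)(C)Oc1ccc2c(c1I)OC(c1ccc(O[Si](C)(C)C(C)(C)C)cc1OC)CC2=O
F2 | step 9 | (2R)-7-[(tert-butyldimethylsilyl)oxy]-2-{4-[(tert-butyldimethylsilyl)oxy]-2-methoxyphenyl}-8-iodochroman-4-one | CC(C)(C)[Si](C)(C)Oc1ccc2c(c1I)O[C@@H](c1ccc(O[Si](C)(C)C(C)(C)C)cc1OC)CC2=O
F3 | step 10 | 7-[(tert-butyldimethylsilyl)oxy]-8-[(2R)-5-methyl-2-(prop-1-en-2-yl)hex-4-en-1-yl]-4H-chromen-4-one | C=C(C)[C@H](CC=C(C)C)Cc1c(O[Si](C)(C)C(C)(C)C)ccc2c(=O)ccoc12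
F4 | step 11 | (2S)-7-hydroxy-2-(4-hydroxy-2-methoxyphenyl)-8-iodochroman-4-one | Oc1ccc2c(c1I)O[C@H](c1ccc(O)cc1OC)CC2=O
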